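**Strategy.** Everything rests on cutting the C1–C8a and C4–C4a bonds of the naphthazarin. This turns the side-chain ring (C1–C4) into a 3-substituted 2,5-bis(silyloxy)furan, a succinic anhydride bis-enol ether, and the ring carrying the C5 and C8 oxygens into p-benzoquinone. Their Diels–Alder reaction forms both bonds at once and, after hydrolysis and enolisation, delivers the unprotected 5,8-dihydroxy-1,4-naphthoquinone directly at the correct oxidation level. It exploits the fact that C1/C4 and C5/C8 are all carbonyl-level carbons of a tautomerisable tetraone. The diene is made in the flask from a γ-hydroxybutenolide, itself the singlet-oxygen product of an (R)-3-furyl carbinol; a final selective esterification adds the β-hydroxyisovalerate.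

Key step: step 4

Remark: the two ring tautomers of a naphthazarin interconvert rapidly, so the tautomer first formed in step 4 and the one drawn for the target are treated as one compound. The hemiacetal carbon of 8 is an inconsequential epimer mixture and is written without configuration.

**Step 1**
Reactants: 1 furan-3-carbaldehyde; 2 allylboronic acid pinacol ester
Product: 4 (R)-1-(furan-3-yl)but-3-en-1-ol, via pinacol borate ester 3 (not isolated)
Conditions: (R)-3,3'-bis(2,4,6-triisopropylphenyl)-1,1'-binaphthyl-2,2'-diyl hydrogen phosphate (5 mol %), toluene, −30 °C; then aqueous NaHCO3 work-up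
Reagents that add atoms: allylboronic acid pinacol ester (2), C=CCB1OC(C)(C)C(C)(C)O1
Why: Chiral-phosphoric-acid-catalysed allylboration runs through a closed chair transition state in which the (R)-catalyst hydrogen-bonds the boronate oxygen and the formyl C–H, so that allyl should be delivered to the Re face of the aldehyde as with other aryl aldehydes, setting the (R)-carbinol.

**Step 2**
Reactants: 4 (R)-1-(furan-3-yl)but-3-en-1-ol; 5 2-methylbut-2-ene
Product: 6 (R)-1-(furan-3-yl)-4-methylpent-3-en-1-ol
Conditions: (H2IMes)(PCy3)Cl2Ru=CHPh (second-generation Grubbs catalyst, 3 mol %), 2-methylbut-2-ene (neat, large excess), 35 °C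
Reagents that add atoms: 2-methylbut-2-ene (5), CC=C(C)C
Why: Olefin cross-metathesis of the terminal alkene with excess 2-methylbut-2-ene transfers an isopropylidene unit and releases propene, turning allyl into prenyl while the furan, the free alcohol and the carbinol stereocentre are untouched.

**Step 3**
Reactants: 6 (R)-1-(furan-3-yl)-4-methylpent-3-en-1-ol
Product: 8 5-hydroxy-4-[(1R)-1-hydroxy-4-methylpent-3-en-1-yl]furan-2(5H)-one, via furan endoperoxide 7 (not isolated)
Conditions: O2, hν (visible light), tetraphenylporphyrin (cat.), iPr2NEt, CH2Cl2, −78 °C, stopped at full conversion of 6; then warm to rt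
Reagents that add atoms: dioxygen, O=O
Why: Singlet oxygen adds [4+2] to the furan, which should react far faster than the trisubstituted alkene at −78 °C, and the hindered amine then removes the bridgehead C–H remote from the side chain of 7 (Kornblum–DeLaMare-type fragmentation) to give the γ-hydroxybutenolide with the carbinol centre unchanged.

**Step 4**
Reactants: 8 5-hydroxy-4-[(1R)-1-hydroxy-4-methylpent-3-en-1-yl]furan-2(5H)-one; 9 p-benzoquinone
Product: 13 shikonin, via tris(trimethylsilyl) furan diene 10 (not isolated), via oxa-bridged cycloadduct 11 (not isolated), via dihydronaphthalenetetraone 12 (not isolated)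
Conditions: Me3SiOTf (3.3 equiv), Et3N (3.6 equiv), Et2O, −78 to 0 °C; ethereal layer cannulated off the separated Et3NH·OTf phase; p-benzoquinone (2 equiv), CH2Cl2, −20 °C to rt; then 0.5 M HCl, THF, 0 °C to rt
Reagents that add atoms: p-benzoquinone (9), O=C1C=CC(=O)C=C1; trimethylsilyl triflate, C[Si](C)(C)OS(=O)(=O)C(F)(F)F (its silyl groups are present only in 10 and 11 and are removed in the hydrolysis)
Why: Silyl triflate and triethylamine silylate both hydroxyls of 8 and then remove the doubly oxygen-flanked C5–H, aromatising the butenolide to the 2,5-bis(silyloxy)furan 10, a very electron-rich cyclic diene. Its furan carbons C2 and C5 add suprafacially across one C=C of p-benzoquinone in a normal-demand Diels–Alder reaction, forming the C1–C8a and C4–C4a bonds at once; the closest known reaction type is the Diels–Alder reaction of 2,5-bis(trimethylsilyloxy)furans with electron-poor alkenes, which gives hydroquinones after hydrolysis. The one ring closed is the six-membered carbocycle C1–C2–C3–C4–C4a–C8a, by intermolecular [4+2] cycloaddition. Acid then cleaves the bridging bis(silyl ketal) of 11 to the C1 and C4 ketones of 12, and double enolisation of C4a–H and C8a–H turns the quinone-derived ring into the 5,8-dihydroxyarene, so the naphthazarin should appear without any oxidant or phenol protection. No new stereocentre survives (the four of 11 are erased on aromatisation), and the (R)-carbinol, masked as its trimethylsilyl ether, is not touched. The step needs cycloaddition to win over conjugate addition or electron transfer, and mono- over bis-addition; this is secured by removing the triflate phase (with excess amine leaving no free silyl triflate) before the quinone is added and by using the quinone in excess, while regiochemistry is moot because the dienophile is symmetrical.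

**Step 5**
Reactants: 13 shikonin; 14 3-hydroxy-3-methylbutanoic acid
Product: 15 beta-HIVS
Conditions: 3-hydroxy-3-methylbutanoic acid (1.5 equiv), DCC, DMAP (cat.), CH2Cl2, 0 °C to rt
Reagents that add atoms: 3-hydroxy-3-methylbutanoic acid (14), CC(C)(O)CC(=O)O
Why: Steglich esterification should acylate only the secondary side-chain hydroxyl, because the two peri-phenols are tied up in strong hydrogen bonds to the quinone carbonyls and the tertiary hydroxyl of the acid is too hindered; acylation at oxygen retains the (R)-configuration.

**Compound list**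
1 | furan-3-carbaldehyde | O=Cc1ccoc1 | starting material
2 | allylboronic acid pinacol ester (2-allyl-4,4,5,5-tetramethyl-1,3,2-dioxaborolane) | C=CCB1OC(C)(C)C(C)(C)O1 | starting material
3 | 2-{[(1R)-1-(furan-3-yl)but-3-en-1-yl]oxy}-4,4,5,5-tetramethyl-1,3,2-dioxaborolane | C=CC[C@@H](OB1OC(C)(C)C(C)(C)O1)c1ccoc1 | intermediate (not isolated)
4 | (R)-1-(furan-3-yl)but-3-en-1-ol | C=CC[C@@H](O)c1ccoc1 | intermediate
5 | 2-methylbut-2-ene | CC=C(C)C | starting material
6 | (R)-1-(furan-3-yl)-4-methylpent-3-en-1-ol | CC(C)=CC[C@@H](O)c1ccoc1 | intermediate
7 | 5-[(1R)-1-hydroxy-4-methylpent-3-en-1-yl]-2,3,7-trioxabicyclo[2.2.1]hept-5-ene (furan endoperoxide, bridgehead mixture) | CC(C)=CC[C@@H](O)C1=CC2OOC1O2 | intermediate (not isolated)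
8 | 5-hydroxy-4-[(1R)-1-hydroxy-4-methylpent-3-en-1-yl]furan-2(5H)-one (hemiacetal epimers) | CC(C)=CC[C@@H](O)C1=CC(=O)OC1O | intermediate
9 | p-benzoquinone | O=C1C=CC(=O)C=C1 | starting material
10 | 3-[(1R)-4-methyl-1-(trimethylsilyloxy)pent-3-en-1-yl]-2,5-bis(trimethylsilyloxy)furan | CC(C)=CC[C@@H](O[Si](C)(C)C)c1cc(O[Si](C)(C)C)oc1O[Si](C)(C)C | intermediate (not isolated)
11 | 2-[(1R)-4-methyl-1-(trimethylsilyloxy)pent-3-en-1-yl]-1,4-bis(trimethylsilyloxy)-1,4,4a,8a-tetrahydro-1,4-epoxynaphthalene-5,8-dione (ring stereoisomer mixture) | CC(C)=CC[C@@H](O[Si](C)(C)C)C1=CC2(O[Si](C)(C)C)OC1(O[Si](C)(C)C)C1C2C(=O)C=CC1=O | intermediate (not isolated)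
12 | 2-[(1R)-1-hydroxy-4-methylpent-3-en-1-yl]-4a,8a-dihydronaphthalene-1,4,5,8-tetraone | CC(C)=CC[C@@H](O)C1=CC(=O)C2C(=O)C=CC(=O)C2C1=O | intermediate (not isolated)
13 | shikonin, 5,8-dihydroxy-2-[(1R)-1-hydroxy-4-methylpent-3-en-1-yl]naphthalene-1,4-dione | CC(C)=CC[C@@H](O)C1=CC(=O)c2c(O)ccc(O)c2C1=O | intermediate
14 | 3-hydroxy-3-methylbutanoic acid | CC(C)(O)CC(=O)O | starting material
15 | beta-HIVS, (1R)-1-(5,8-dihydroxy-1,4-dioxo-1,4-dihydronaphthalen-2-yl)-4-methylpent-3-en-1-yl 3-hydroxy-3-methylbutanoate | CC(C)=CC[C@@H](OC(=O)CC(C)(C)O)C1=CC(=O)c2c(O)ccc(O)c2C1=O | target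

**Total step count:** 5. **Longest linear sequence:** 5 steps.

**Steps most likely to fail**

Step 4. The electron-rich diene may be consumed by electron transfer to the quinone, or by conjugate addition onto it, faster than it cycloadds. The fallback sets out from 8 and removes the redox-active partner. Diene 10 is generated as before and heated in toluene at 60 °C with commercial 4,4-dimethoxycyclohexa-2,5-dien-1-one (COC1(OC)C=CC(=O)C=C1), a non-oxidising masked quinone. This should give the ketal cycloadduct F1 (either ketal regioisomer serves). Treatment with 0.5 M HCl in THF cleaves the silyl groups and the dimethyl ketal together, and the resulting tetraone 12 enolises, so the route is rejoined at 13.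

Step 3. Over-oxidation may occur through an ene reaction of singlet oxygen at the prenyl double bond in competition with furan cycloaddition. The fallback sets out from 4 and changes the order of events. The furan is photooxygenated under the conditions of step 3 while the alkene is still terminal, and therefore inert to singlet oxygen, giving 5-hydroxy-4-[(1R)-1-hydroxybut-3-en-1-yl]furan-2(5H)-one F2. Cross-metathesis of F2 with 5 under the conditions of step 2 then installs the prenyl group, the electron-poor butenolide alkene staying out of the metathesis. The route is rejoined at 8.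

Step 5. Self-acylation or β-lactonisation of the activated β-hydroxy acid may outrun acylation of the hindered secondary alcohol. The fallback sets out from 13 and 14 and masks the tertiary hydroxyl. Acid 14 is silylated twice (Et3SiCl, imidazole, DMF) to triethylsilyl 3-methyl-3-(triethylsilyloxy)butanoate F3. The silyl ester is cleaved selectively (K2CO3, MeOH/H2O, then mild acidification) to 3-methyl-3-(triethylsilyloxy)butanoic acid F4. F4 is coupled with 13 (DCC, DMAP, CH2Cl2) to the triethylsilyl ether of the target F5, and HF·pyridine in THF at 0 °C frees the tertiary alcohol. The route is rejoined at 15.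

**Further compounds**
F1 | step 4 | C5 dimethyl ketal of cycloadduct 11 (drawn as one regioisomer) | CC(C)=CC[C@@H](O[Si](C)(C)C)C1=CC2(O[Si](C)(C)C)OC1(O[Si](C)(C)C)C1C2C(OC)(OC)C=CC1=O
F2 | step 3 | 5-hydroxy-4-[(1R)-1-hydroxybut-3-en-1-yl]furan-2(5H)-one | C=CC[C@@H](O)C1=CC(=O)OC1O
F3 | step 5 | triethylsilyl 3-methyl-3-(triethylsilyloxy)butanoate | CC[Si](CC)(CC)OC(C)(C)CC(=O)O[Si](CC)(CC)CC
F4 | step 5 | 3-methyl-3-(triethylsilyloxy)butanoic acid | CC[Si](CC)(CC)OC(C)(C)CC(=O)O
F5 | step 5 | (1R)-1-(5,8-dihydroxy-1,4-dioxo-1,4-dihydronaphthalen-2-yl)-4-methylpent-3-en-1-yl 3-methyl-3-(triethylsilyloxy)butanoate | CC(C)=CC[C@@H](OC(=O)CC(C)(C)O[Si](CC)(CC)CC)C1=CC(=O)c2c(O)ccc(O)c2C1=O
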